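## Analysis of the target

Compound 29 is a linear tetramer of four six-membered polyketide rings held together by three CH2 bridges. Ring A is an enolised 2-butanoyl-4,4-dimethylcyclohexane-1,3,5-trione (a filicinic acid unit). Rings B and C are butanoylphloroglucinols whose two remaining carbons both carry bridges. Ring D is a butanoylphloroglucinol whose last carbon carries a methyl group. There is no stereocentre; ring A exists as rapidly interconverting enol tautomers, of which the SMILES shows one. The eleven hydroxyl groups are acidic and mostly chelated to a neighbouring ketone, and the unacylated polyphenols on the way are air-sensitive. The Ar–CH2–Ar bridges between such electron-rich rings are the fragile element: in base they can fragment to a quinone methide and a ring anion and recombine at random, and in strong acid they can be cut by ipso attack. The difficulty is therefore sequence and regiochemistry: four nearly identical nucleophilic rings must be placed in a fixed order, each with exactly one butanoyl group, and unsymmetrical bridges must be made without statistical mixtures. The strategy rests on ring D, whose carbons alternate as C(OH), C(CH3), C(OH), C(butanoyl), C(OH), C(CH2 to ring C). This 1,3,5-trioxygenated pattern maps onto a four-carbon 3-alkoxycyclobutenone (C=O, CH, C–O, CH–CH2Ar) plus a two-carbon siloxyalkyne (C–CH3, C–O).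

## Retrosynthetic reasoning

**Central bridge.** Target 29 is cut at both C–C bonds of the methylene between rings B and C. This gives the ring A–ring B dimer 27 and the ring C–ring D dimer 22. Each half has exactly one unsubstituted ring carbon (on ring B in 27, on ring C in 22), so the bridge can go to one place only. The forward reaction aminomethylates 22 to the Mannich base 28, which transfers its CH2 to 27 through a quinone methide; the coupling is directional instead of a three-component statistical condensation.

**Ring A–ring B bridge.** Dimer 27 is cut at the bridge into butyrylfilicinic acid 25 and butanoylphloroglucinol 24, again through a Mannich base (26) of the partner that has a single free carbon. Triketone 25 comes from 24 by geminal C-methylation, and 24 from phloroglucinol 23 by Friedel–Crafts acylation. Ketone 24 thus serves rings A and B.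

**Both butanoyl groups of the ring C–ring D half.** Dimer 22 is taken back to its 2-ethyl ether 21 and then, by removing both acyl groups, to the pentaphenol 20. Ring D's acyl group must come after ring D exists, because it sits on the one ring CH that the ring construction leaves. Ring C has two more free carbons of the same kind, so a ring-D-selective acylation of a protected intermediate cannot be relied on. Both rings are therefore acylated together on the free phenols, where a first chelated acyl group deactivates its ring and each ring should stop at one. The ethyl ether goes last: the ortho ketone makes it easy to cleave, and the doubly acylated bridge tolerates the Lewis acid.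

**Protecting groups.** Pentaphenol 20 comes from diol 19 by hydrogenolysis of three benzyl ethers, and 19 from the benzannulation product 18 by desilylation. The benzyl ethers are removed before any Lewis acid is used, so that no benzyl cation can re-alkylate the rings.

**Ring D (key disconnection).** Phenol 18 is cut at three ring bonds: C(OH)–C(CH3), C(OSi)–C(H) and C(OH)–C(CH2Ar). This leads to cyclobutenone 9 and siloxypropyne 13. The cut puts the three different carbon substituents of ring D in place unambiguously and leaves one ring CH exactly where the butanoyl group belongs. The bridge to ring C is already part of the carbon skeleton, so this bridge needs no one-carbon condensation.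

**Cyclobutenone.** Compound 9 is cut at two ring bonds into the arylmethylketene 8 and ethoxyacetylene 6. Ketene 8 is generated from acid chloride 7, and this from the propanoic acid 5.

**Side chain.** Acid 5 comes from cinnamic acid 4 by alkene reduction, and 4 from aldehyde 2 and malonic acid 3 by condensation and decarboxylation. Aldehyde 2 is the tribenzyl ether of 2,4,6-trihydroxybenzaldehyde 1. The aldehyde carbon of 1 becomes the ring C–ring D bridge.

**Siloxyalkyne.** Compound 13 is the O-silylated ynolate 12, which arises from the dibromo enolate 11 by 1,2-shift; 11 comes from ethyl acetate 10 by one-carbon homologation.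

## Alternatives that were turned down

**Alternative 1:** Rings B and C are each taken back to a 4-hydroxy-2-pyranone, with the central bridge already present in the methylene-bis(pyranone) A2. In the forward step an alkoxide base opens both lactones; in each half the side-chain methylene between two ketones condenses onto the new ester (Claisen) and closes a benzene ring, giving A1. In its favour, both middle rings, their butanoyl groups and the central bridge arrive in one operation, without protecting groups or late acylation. On step economy for the B–C portion it is clearly stronger than the chosen route. Against it, A1 is symmetrical with one free carbon on each ring, whereas the target needs ring A on one side and ring D on the other. The desymmetrisation is statistical and falls on an advanced intermediate. Both outer bridges then have to be made by one-carbon condensations on a compound that already holds an exchange-prone bridge. The doubly opened poly-β-keto ester also has many enolisable sites and can reclose to pyranones or cross-condense between the two chains. The chosen route has one statistical alkylation (step 13), but it falls on the cheap ketone 24 used in excess. In exchange it offers a ring C–ring D bridge fixed by the skeleton, and a last coupling between partners that each have a single reactive carbon.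

**Alternative 2:** Ring A is cut between its acyl-bearing carbon and the enol carbon next to the quaternary carbon, giving the open-chain triketo ester A4. In the forward step an alkoxide deprotonates the 1,3-diketone methylene of A4, which attacks the ester next to the gem-dimethyl carbon (Dieckmann-type Claisen) to give A3. In its favour, the gem-dimethyl group and the ring A–ring B bridge are fixed in the chain, so neither a statistical C-methylation nor a bridging condensation is needed there. On regiocontrol at ring A it is stronger than step 12 of the chosen route. Against it, the key step is spent on the ring that is one step from 24. A4 needs a multistep synthesis (quaternary centre, three ketones, a C-benzylated diketone) and can cyclise to a pyranone or undergo retro-Claisen cleavage. Ring B arrives benzylated and unacylated, so it must later be acylated once at one of two carbons beside the sensitive triketone. Rings C and D and two bridges still remain. The chosen strategy offers a short, if unselective, entry to ring A and puts its effort on the ring D end, where three different carbon substituents must be placed.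

**Alternative 3:** Ring C is cut at the two ring bonds on either side of its C(OEt)–C(acyl) edge, giving the doubly arylmethylated bis(silyloxy)diene A7 and the alkynone A6. In the forward step the diene adds to the push–pull alkyne and the adduct aromatises by loss of the alcohol to give A5. In its favour, it is the most convergent plan: ring C forms in the middle with both of its bridges and its butanoyl group in place. It is stronger than the chosen route in convergency and in fixing two bridges by skeleton. Against it, A7 carries bulky arylmethyl groups at C2 and C4, and terminally substituted dienes of this type add slowly and raise a geometry question. A7 needs sequential α- and γ-alkylation with unstable electron-rich benzyl halides. Rings B and D arrive as unacylated benzyl ethers, so one acyl group each must still be placed (ring B has two sites) beside an acylated ring C. Ring A and an ethyl ether remain as well. The chosen strategy uses small, unhindered, strongly polarised partners in a known reaction class and needs only one arylmethyl arm, made by ordinary carbonyl chemistry.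

Key step: step 6

Remark on the chemistry: ring A is treated as a freely tautomerising enolised triketone and is written as the tautomer of the target SMILES; compounds 9, 15 and 17 are racemic and their stereocentres disappear on aromatisation.

## Route

Step 1
Reactants: 1 2,4,6-trihydroxybenzaldehyde
Product: 2 2,4,6-tris(benzyloxy)benzaldehyde
Conditions: BnBr (3.6 equiv), K2CO3, DMF, 60 °C
Reagents that add atoms: benzyl bromide, BrCc1ccccc1
Why: Williamson O-alkylation; the formyl group makes the ring a vinylogous acid, so O-alkylation should outrun C-benzylation, and excess bromide with mild heating should drive the chelated ortho hydroxyls to completion.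

Step 2
Reactants: 2 2,4,6-tris(benzyloxy)benzaldehyde, 3 malonic acid
Product: 4 (2E)-3-[2,4,6-tris(benzyloxy)phenyl]prop-2-enoic acid
Conditions: pyridine, piperidine (cat.), 95 °C
Reagents that add atoms: none
Why: Knoevenagel–Doebner condensation; the malonate adduct loses water and then CO2 in hot pyridine, which should give the E acid only, and the two ortho benzyloxy groups slow but do not block the addition.

Step 3
Reactants: 4 (2E)-3-[2,4,6-tris(benzyloxy)phenyl]prop-2-enoic acid
Product: 5 3-[2,4,6-tris(benzyloxy)phenyl]propanoic acid
Conditions: H2 (4 atm), RhCl(PPh3)3 (5 mol %), THF/EtOH, 45 °C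
Reagents that add atoms: none
Why: Homogeneous hydrogenation with RhCl(PPh3)3 saturates the disubstituted conjugated alkene but does not hydrogenolyse aryl benzyl ethers, which a palladium catalyst would remove at this stage.

Step 4
Reactants: 5 3-[2,4,6-tris(benzyloxy)phenyl]propanoic acid, 6 ethoxyacetylene
Product: 9 3-ethoxy-4-{[2,4,6-tris(benzyloxy)phenyl]methyl}cyclobut-2-en-1-one (racemic), via acid chloride 7 (not isolated), via arylmethylketene 8 (not isolated)
Conditions: 1-chloro-N,N,2-trimethylprop-1-en-1-amine, CH2Cl2, 0 → 25 °C; then 6 (3 equiv), Et3N (slow addition), Et2O, 25 → 35 °C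
Reagents that add atoms: none
Why: The neutral α-chloroenamine gives the acid chloride without HCl or an acylating by-product that could attack the very electron-rich ring; Et3N then forms the aldoketene, which undergoes [2+2] cycloaddition with the ynol ether, its carbonyl carbon bonding to the unsubstituted alkyne carbon, to give the 3-ethoxy-4-substituted cyclobutenone. Slow base addition and excess alkyne should keep ketene dimerisation down.

Step 5
Reactants: 10 ethyl acetate
Product: 13 triisopropyl(prop-1-yn-1-yloxy)silane, via dibromo enolate 11 (not isolated), via lithium ynolate 12 (not isolated)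
Conditions: CH2Br2, lithium 2,2,6,6-tetramethylpiperidide, THF, −78 °C; n-BuLi, −78 → 25 °C; iPr3SiCl, −78 → 0 °C
Reagents that add atoms: dibromomethane, BrCBr; chlorotriisopropylsilane, CC(C)[Si](Cl)(C(C)C)C(C)C
Why: Kowalski ester homologation; dibromomethyllithium adds to the ester, the derived dibromo enolate undergoes bromine–lithium exchange and 1,2-shift of the methyl group to the ynolate, and the bulky chlorosilane should trap it on oxygen.

Step 6
Reactants: 9 3-ethoxy-4-{[2,4,6-tris(benzyloxy)phenyl]methyl}cyclobut-2-en-1-one, 13 triisopropyl(prop-1-yn-1-yloxy)silane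
Product: 18 3-ethoxy-6-methyl-5-[(triisopropylsilyl)oxy]-2-{[2,4,6-tris(benzyloxy)phenyl]methyl}phenol, via vinylketene 14 (not isolated), via vinylcyclobutenone 15 (not isolated), via dienylketene 16 (not isolated), via cyclohexadienone 17 (not isolated)
Conditions: 13 (2 equiv), toluene, 80 → 110 °C, Ar
Reagents that add atoms: none
Why: Danheiser benzannulation, a thermal cascade: 4π electrocyclic opening of 9 gives vinylketene 14, whose ketene C=C adds the siloxyalkyne in a [2+2] cycloaddition to give 15; reversible 4π opening of 15 gives dienylketene 16, which closes ring D by a 6π disrotatory electrocyclisation between the ketene carbon and the CH–CH2Ar terminus to give 17, and tautomerisation gives phenol 18. The closest known reaction type is the benzannulation of cyclobutenones with siloxyalkynes to resorcinol monosilyl ethers. The required regiochemistry (methyl next to the new hydroxyl, siloxy next to the ring CH) is fixed in the [2+2] step by polarisation: the nucleophilic methyl-bearing carbon of the ynol ether attacks the electrophilic ketene carbonyl carbon. The arylmethyl group, a donor at C4 of 9, should rotate outward, so 14 has no allylic hydrogen placed for a 1,5-shift; only the isomer of 16 with the ketene and the ethoxyvinyl group cis can cyclise, and the reversible opening of 15 should feed material through it. No stereocentre survives, since those of 9, 15 and 17 are destroyed on aromatisation. Acylation of the product phenol by 14 should be held back by the two ortho substituents of the new hydroxyl and by the excess of alkyne; the benzyl, silyl and enol ethers are inert under neutral thermal conditions.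

Step 7
Reactants: 18 3-ethoxy-6-methyl-5-[(triisopropylsilyl)oxy]-2-{[2,4,6-tris(benzyloxy)phenyl]methyl}phenol
Product: 19 5-ethoxy-2-methyl-4-{[2,4,6-tris(benzyloxy)phenyl]methyl}benzene-1,3-diol
Conditions: Bu4NF, AcOH, THF, 0 °C
Reagents that add atoms: none
Why: Fluoride cleaves the aryl silyl ether; acetic acid buffers the phenoxide so that the electron-rich resorcinol is not exposed to base and air, and the benzyl and ethyl ethers are inert.

Step 8
Reactants: 19 5-ethoxy-2-methyl-4-{[2,4,6-tris(benzyloxy)phenyl]methyl}benzene-1,3-diol
Product: 20 2-[(6-ethoxy-2,4-dihydroxy-3-methylphenyl)methyl]benzene-1,3,5-triol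
Conditions: H2 (1 atm), Pd/C, EtOAc/MeOH, 25 °C
Reagents that add atoms: none
Why: Hydrogenolysis of the three aryl benzyl ethers; nothing else in 19 is reducible and the diarylmethane C–C bonds are not cleaved. Compound 20 is air-sensitive and should be used at once.

Step 9
Reactants: 20 2-[(6-ethoxy-2,4-dihydroxy-3-methylphenyl)methyl]benzene-1,3,5-triol
Product: 21 1-{3-[(3-butanoyl-2,4,6-trihydroxyphenyl)methyl]-2-ethoxy-4,6-dihydroxy-5-methylphenyl}butan-1-one
Conditions: PrCOCl (2.2 equiv), AlCl3 (6 equiv), CH2Cl2/MeNO2, 0 → 25 °C; aq. HCl
Reagents that add atoms: butanoyl chloride, CCCC(Cl)=O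
Why: Friedel–Crafts C-acylation of phloroglucinol-type rings; ring C has two equivalent free carbons and ring D one, and the first acyl group on each ring, held coplanar by a chelated ortho hydroxyl, deactivates that ring, so two equivalents should place one butanoyl group per ring without any need to tell the rings apart. The benzyl ethers are already gone, so the Lewis acid cannot release benzyl cations.

Step 10
Reactants: 21 1-{3-[(3-butanoyl-2,4,6-trihydroxyphenyl)methyl]-2-ethoxy-4,6-dihydroxy-5-methylphenyl}butan-1-one
Product: 22 1-{3-[(3-butanoyl-2,4,6-trihydroxyphenyl)methyl]-2,4,6-trihydroxy-5-methylphenyl}butan-1-one (ring C–ring D dimer)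
Conditions: BBr3 (8 equiv), CH2Cl2, −78 → 0 °C; H2O
Reagents that add atoms: none
Why: Lewis-acid ether cleavage assisted by chelation; boron binds the ketone and the ortho ethoxy oxygen and bromide attacks the ethyl group. Both rings are now acylated, which should make the bridge resistant to acid, and any ethyl ether already lost in step 9 converges here.

Step 11
Reactants: 23 phloroglucinol
Product: 24 1-(2,4,6-trihydroxyphenyl)butan-1-one
Conditions: PrCOCl (1.05 equiv), AlCl3, CH2Cl2/MeNO2, 0 → 40 °C; aq. HCl
Reagents that add atoms: butanoyl chloride, CCCC(Cl)=O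
Why: Friedel–Crafts mono-acylation of phloroglucinol; the chelated acyl group deactivates the ring against a second acylation.

Step 12
Reactants: 24 1-(2,4,6-trihydroxyphenyl)butan-1-one
Product: 25 2-butanoyl-3,5-dihydroxy-4,4-dimethylcyclohexa-2,5-dien-1-one (butyrylfilicinic acid)
Conditions: MeI (2.2 equiv), NaOMe, MeOH, 0 → 25 °C
Reagents that add atoms: iodomethane, CI
Why: Dearomatising C-alkylation of the acylphloroglucinol anion; two methyl groups on one ring carbon give the enolised triketone, and the mono-, 3,5-di- and trimethylated by-products should be separable.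

Step 13
Reactants: 25 2-butanoyl-3,5-dihydroxy-4,4-dimethylcyclohexa-2,5-dien-1-one, 24 1-(2,4,6-trihydroxyphenyl)butan-1-one
Product: 27 2-butanoyl-6-[(3-butanoyl-2,4,6-trihydroxyphenyl)methyl]-3,5-dihydroxy-4,4-dimethylcyclohexa-2,5-dien-1-one (ring A–ring B dimer), via Mannich base 26 (not isolated)
Conditions: Me2N=CH2 I (0.95 equiv), NaOAc, MeCN, 25 °C; then 24 (3 equiv), dioxane, 90 °C
Reagents that add atoms: dimethylmethylideneammonium iodide, C=[N+](C)C.[I-]
Why: Mannich reaction at the single free ring carbon of 25, then thermal loss of dimethylamine to a 6-methylene triketone that the free ring carbon of 24 captures by Michael addition and rearomatisation. The substoichiometric iminium salt leaves no one-carbon electrophile for 24, and the excess of 24 should suppress a second alkylation of ring B.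

Step 14
Reactants: 22 1-{3-[(3-butanoyl-2,4,6-trihydroxyphenyl)methyl]-2,4,6-trihydroxy-5-methylphenyl}butan-1-one, 27 2-butanoyl-6-[(3-butanoyl-2,4,6-trihydroxyphenyl)methyl]-3,5-dihydroxy-4,4-dimethylcyclohexa-2,5-dien-1-one
Product: 29 2-butanoyl-6-{[3-butanoyl-5-({3-butanoyl-5-[(3-butanoyl-2,4,6-trihydroxy-5-methylphenyl)methyl]-2,4,6-trihydroxyphenyl}methyl)-2,4,6-trihydroxyphenyl]methyl}-3,5-dihydroxy-4,4-dimethylcyclohexa-2,5-dien-1-one (target), via Mannich base 28 (not isolated)
Conditions: Me2N=CH2 I (0.95 equiv), NaOAc, MeCN, 25 °C; then 27 (1.5 equiv), dioxane, 90 °C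
Reagents that add atoms: dimethylmethylideneammonium iodide, C=[N+](C)C.[I-]
Why: Mannich reaction and quinone methide transfer as in step 13; ring C of 22 has one free carbon and ring D none, so aminomethylation is site-unique, and the ortho-quinone methide from 28 should be captured by the only free carbon of 27, on ring B. The acetate buffer avoids alkali, under which the bridges exchange.

## Compound list

1 | 2,4,6-trihydroxybenzaldehyde | O=Cc1c(O)cc(O)cc1O | starting material
2 | 2,4,6-tris(benzyloxy)benzaldehyde | O=Cc1c(OCc2ccccc2)cc(OCc2ccccc2)cc1OCc1ccccc1 | intermediate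
3 | malonic acid | OC(=O)CC(O)=O | starting material
4 | (2E)-3-[2,4,6-tris(benzyloxy)phenyl]prop-2-enoic acid | OC(=O)/C=C/c1c(OCc2ccccc2)cc(OCc2ccccc2)cc1OCc1ccccc1 | intermediate
5 | 3-[2,4,6-tris(benzyloxy)phenyl]propanoic acid | OC(=O)CCc1c(OCc2ccccc2)cc(OCc2ccccc2)cc1OCc1ccccc1 | intermediate
6 | ethoxyacetylene | CCOC#C | starting material
7 | 3-[2,4,6-tris(benzyloxy)phenyl]propanoyl chloride | ClC(=O)CCc1c(OCc2ccccc2)cc(OCc2ccccc2)cc1OCc1ccccc1 | intermediate (not isolated)
8 | 3-[2,4,6-tris(benzyloxy)phenyl]prop-1-en-1-one (arylmethylketene) | O=C=CCc1c(OCc2ccccc2)cc(OCc2ccccc2)cc1OCc1ccccc1 | intermediate (not isolated)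
9 | 3-ethoxy-4-{[2,4,6-tris(benzyloxy)phenyl]methyl}cyclobut-2-en-1-one (racemic) | CCOC1=CC(=O)C1Cc1c(OCc2ccccc2)cc(OCc2ccccc2)cc1OCc1ccccc1 | intermediate
10 | ethyl acetate | CCOC(C)=O | starting material
11 | lithium 1,1-dibromoprop-1-en-2-olate | [Li+].CC([O-])=C(Br)Br | intermediate (not isolated)
12 | lithium prop-1-yn-1-olate | [Li+].CC#C[O-] | intermediate (not isolated)
13 | triisopropyl(prop-1-yn-1-yloxy)silane | CC#CO[Si](C(C)C)(C(C)C)C(C)C | intermediate
14 | (3Z)-3-ethoxy-5-[2,4,6-tris(benzyloxy)phenyl]penta-1,3-dien-1-one | O=C=C/C(OCC)=C/Cc1c(OCc2ccccc2)cc(OCc2ccccc2)cc1OCc1ccccc1 | intermediate (not isolated)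
15 | 4-{(1Z)-1-ethoxy-3-[2,4,6-tris(benzyloxy)phenyl]prop-1-en-1-yl}-2-methyl-3-[(triisopropylsilyl)oxy]cyclobut-2-en-1-one (racemic) | CC1=C(O[Si](C(C)C)(C(C)C)C(C)C)C(/C(OCC)=C/Cc2c(OCc3ccccc3)cc(OCc3ccccc3)cc2OCc2ccccc2)C1=O | intermediate (not isolated)
16 | (3E,5Z)-5-ethoxy-2-methyl-3-[(triisopropylsilyl)oxy]-7-[2,4,6-tris(benzyloxy)phenyl]hepta-1,3,5-trien-1-one | O=C=C(C)/C(O[Si](C(C)C)(C(C)C)C(C)C)=C\C(OCC)=C\Cc1c(OCc2ccccc2)cc(OCc2ccccc2)cc1OCc1ccccc1 | intermediate (not isolated)
17 | 5-ethoxy-2-methyl-3-[(triisopropylsilyl)oxy]-6-{[2,4,6-tris(benzyloxy)phenyl]methyl}cyclohexa-2,4-dien-1-one (racemic) | CC1=C(O[Si](C(C)C)(C(C)C)C(C)C)C=C(OCC)C(Cc2c(OCc3ccccc3)cc(OCc3ccccc3)cc2OCc2ccccc2)C1=O | intermediate (not isolated)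
18 | 3-ethoxy-6-methyl-5-[(triisopropylsilyl)oxy]-2-{[2,4,6-tris(benzyloxy)phenyl]methyl}phenol | Cc1c(O)c(Cc2c(OCc3ccccc3)cc(OCc3ccccc3)cc2OCc2ccccc2)c(OCC)cc1O[Si](C(C)C)(C(C)C)C(C)C | intermediate
19 | 5-ethoxy-2-methyl-4-{[2,4,6-tris(benzyloxy)phenyl]methyl}benzene-1,3-diol | Cc1c(O)c(Cc2c(OCc3ccccc3)cc(OCc3ccccc3)cc2OCc2ccccc2)c(OCC)cc1O | intermediate
20 | 2-[(6-ethoxy-2,4-dihydroxy-3-methylphenyl)methyl]benzene-1,3,5-triol | Cc1c(O)c(Cc2c(O)cc(O)cc2O)c(OCC)cc1O | intermediate
21 | 1-{3-[(3-butanoyl-2,4,6-trihydroxyphenyl)methyl]-2-ethoxy-4,6-dihydroxy-5-methylphenyl}butan-1-one | CCCC(=O)c1c(O)cc(O)c(Cc2c(O)c(C)c(O)c(C(=O)CCC)c2OCC)c1O | intermediate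
22 | 1-{3-[(3-butanoyl-2,4,6-trihydroxyphenyl)methyl]-2,4,6-trihydroxy-5-methylphenyl}butan-1-one | CCCC(=O)c1c(O)cc(O)c(Cc2c(O)c(C)c(O)c(C(=O)CCC)c2O)c1O | intermediate
23 | phloroglucinol (benzene-1,3,5-triol) | Oc1cc(O)cc(O)c1 | starting material
24 | 1-(2,4,6-trihydroxyphenyl)butan-1-one | CCCC(=O)c1c(O)cc(O)cc1O | intermediate
25 | 2-butanoyl-3,5-dihydroxy-4,4-dimethylcyclohexa-2,5-dien-1-one | CCCC(=O)C1=C(O)C(C)(C)C(O)=CC1=O | intermediate
26 | 2-butanoyl-6-[(dimethylamino)methyl]-3,5-dihydroxy-4,4-dimethylcyclohexa-2,5-dien-1-one | CCCC(=O)C1=C(O)C(C)(C)C(O)=C(CN(C)C)C1=O | intermediate (not isolated)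
27 | 2-butanoyl-6-[(3-butanoyl-2,4,6-trihydroxyphenyl)methyl]-3,5-dihydroxy-4,4-dimethylcyclohexa-2,5-dien-1-one | CCCC(=O)C1=C(O)C(C)(C)C(O)=C(Cc2c(O)cc(O)c(C(=O)CCC)c2O)C1=O | intermediate
28 | 1-{3-[(3-butanoyl-2,4,6-trihydroxy-5-methylphenyl)methyl]-5-[(dimethylamino)methyl]-2,4,6-trihydroxyphenyl}butan-1-one | CCCC(=O)c1c(O)c(CN(C)C)c(O)c(Cc2c(O)c(C)c(O)c(C(=O)CCC)c2O)c1O | intermediate (not isolated)
29 | 2-butanoyl-6-{[3-butanoyl-5-({3-butanoyl-5-[(3-butanoyl-2,4,6-trihydroxy-5-methylphenyl)methyl]-2,4,6-trihydroxyphenyl}methyl)-2,4,6-trihydroxyphenyl]methyl}-3,5-dihydroxy-4,4-dimethylcyclohexa-2,5-dien-1-one | CCCC(=O)C1=C(O)C(C)(C)C(O)=C(Cc2c(O)c(Cc3c(O)c(Cc4c(O)c(C)c(O)c(C(=O)CCC)c4O)c(O)c(C(=O)CCC)c3O)c(O)c(C(=O)CCC)c2O)C1=O | target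

## Step count and least certain steps

Total: 14 steps. Longest linear sequence: 10 steps (1, 2, 3, 4, 6, 7, 8, 9, 10, 14).

**Step 6 (key step).** The cyclobutenone is a vinylogous ester and may open slowly. At the temperature then needed, the siloxyalkyne can isomerise to a silylketene, and the product phenol can be esterified by the vinylketene, so material is lost before the [2+2] step. Fallback, setting out from 24 and returning at 22: 2-methylbenzene-1,3,5-triol F1 (commercial) would be mono-butanoylated (butanoyl chloride, AlCl3) to 1-(2,4,6-trihydroxy-3-methylphenyl)butan-1-one F2. F2 would be aminomethylated at its single free ring carbon (dimethylmethylideneammonium iodide, NaOAc) to 1-{3-[(dimethylamino)methyl]-2,4,6-trihydroxy-5-methylphenyl}butan-1-one F3. F3 heated with an excess of 24 in dioxane should give 22 by quinone methide transfer.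

**Step 9.** Before both rings are deactivated, the Lewis acid can cut or exchange the methylene bridge by ipso protonation or ipso acylation of the unacylated rings. Over-acylation of ring C and air oxidation of 20 are further losses. Fallback, setting out from 19 and returning at 22: 19 would be O-methylated on both phenols (MeI, K2CO3, DMF) to 1,3,5-tris(benzyloxy)-2-[(6-ethoxy-2,4-dimethoxy-3-methylphenyl)methyl]benzene F4. Both rings, now plain trialkoxybenzenes, would be acylated without a metal Lewis acid by the mixed anhydride of butanoic acid and trifluoroacetic anhydride (CH2Cl2, 0 → 25 °C). This should give 1-{3-[(3-butanoyl-2,4,6-tris(benzyloxy)phenyl)methyl]-2-ethoxy-4,6-dimethoxy-5-methylphenyl}butan-1-one F5. Hydrogenolysis (H2, Pd/C) would give 1-{3-[(3-butanoyl-2,4,6-trihydroxyphenyl)methyl]-2-ethoxy-4,6-dimethoxy-5-methylphenyl}butan-1-one F6, and BBr3 would cleave the two methyl ethers and the ethyl ether to give 22.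

**Step 14.** During the heating, existing bridges can undergo retro-Michael fragmentation and recombination; loss of the triketone ring A from 27 is the easiest such path and would scramble the ring sequence. The quinone methide from 28 can also self-condense. Fallback, setting out from 22 and returning at 29: the Mannich base 28, made as in step 14, would be heated with an excess of 24 to give 1-{3-[(3-butanoyl-2,4,6-trihydroxyphenyl)methyl]-5-[(3-butanoyl-2,4,6-trihydroxy-5-methylphenyl)methyl]-2,4,6-trihydroxyphenyl}butan-1-one F10, the ring B–C–D trimer. F10 has one free ring carbon, on ring B, and would be alkylated there by the Mannich base 26, generated from 25 as in step 13, to give 29. The last bond formed is then the ring A–ring B bridge, and no bridge to the readily leaving triketone ring is exposed to a second coupling.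

**Step 12.** The C-methylation can stop at the monomethyl stage, distribute the two methyl groups over both ring carbons, or go on to tri- and tetramethyl products; O-methylation is also possible. Fallback, setting out from 23 and returning at 25: 23 would be diacylated (butanoyl chloride, 2.2 equiv, AlCl3) to 1,1'-(2,4,6-trihydroxy-1,3-phenylene)di(butan-1-one) F7, which has a single free ring carbon. Geminal dimethylation there (MeI, NaOMe) would give 2,6-dibutanoyl-3,5-dihydroxy-4,4-dimethylcyclohexa-2,5-dien-1-one F8. Retro-Claisen removal of both acyl groups in hot aqueous H2SO4 would give 3,5-dihydroxy-4,4-dimethylcyclohexa-2,5-dien-1-one F9 (filicinic acid), and mono-C-butanoylation (butanoyl chloride, AlCl3) would give 25.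

## Further compounds

F1 | step 6 | 2-methylbenzene-1,3,5-triol | Cc1c(O)cc(O)cc1O
F2 | step 6 | 1-(2,4,6-trihydroxy-3-methylphenyl)butan-1-one | CCCC(=O)c1c(O)c(C)c(O)cc1O
F3 | step 6 | 1-{3-[(dimethylamino)methyl]-2,4,6-trihydroxy-5-methylphenyl}butan-1-one | CCCC(=O)c1c(O)c(C)c(O)c(CN(C)C)c1O
F4 | step 9 | 1,3,5-tris(benzyloxy)-2-[(6-ethoxy-2,4-dimethoxy-3-methylphenyl)methyl]benzene | Cc1c(OC)c(Cc2c(OCc3ccccc3)cc(OCc3ccccc3)cc2OCc2ccccc2)c(OCC)cc1OC
F5 | step 9 | 1-{3-[(3-butanoyl-2,4,6-tris(benzyloxy)phenyl)methyl]-2-ethoxy-4,6-dimethoxy-5-methylphenyl}butan-1-one | CCCC(=O)c1c(OCc2ccccc2)cc(OCc2ccccc2)c(Cc2c(OC)c(C)c(OC)c(C(=O)CCC)c2OCC)c1OCc1ccccc1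
F6 | step 9 | 1-{3-[(3-butanoyl-2,4,6-trihydroxyphenyl)methyl]-2-ethoxy-4,6-dimethoxy-5-methylphenyl}butan-1-one | CCCC(=O)c1c(O)cc(O)c(Cc2c(OC)c(C)c(OC)c(C(=O)CCC)c2OCC)c1O
F7 | step 12 | 1,1'-(2,4,6-trihydroxy-1,3-phenylene)di(butan-1-one) | CCCC(=O)c1c(O)cc(O)c(C(=O)CCC)c1O
F8 | step 12 | 2,6-dibutanoyl-3,5-dihydroxy-4,4-dimethylcyclohexa-2,5-dien-1-one | CCCC(=O)C1=C(O)C(C)(C)C(O)=C(C(=O)CCC)C1=O
F9 | step 12 | 3,5-dihydroxy-4,4-dimethylcyclohexa-2,5-dien-1-one (filicinic acid) | CC1(C)C(O)=CC(=O)C=C1O
F10 | step 14 | 1-{3-[(3-butanoyl-2,4,6-trihydroxyphenyl)methyl]-5-[(3-butanoyl-2,4,6-trihydroxy-5-methylphenyl)methyl]-2,4,6-trihydroxyphenyl}butan-1-one | CCCC(=O)c1c(O)cc(O)c(Cc2c(O)c(Cc3c(O)c(C)c(O)c(C(=O)CCC)c3O)c(O)c(C(=O)CCC)c2O)c1O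
A1 | alternative 1 | bis(3-butanoyl-2,4,6-trihydroxyphenyl)methane | CCCC(=O)c1c(O)cc(O)c(Cc2c(O)cc(O)c(C(=O)CCC)c2O)c1O
A2 | alternative 1 | 3,3'-methylenebis[4-hydroxy-6-(2-oxopentyl)-2H-pyran-2-one] | CCCC(=O)CC1=CC(O)=C(CC2=C(O)C=C(CC(=O)CCC)OC2=O)C(=O)O1
A3 | alternative 2 | 2-butanoyl-3,5-dihydroxy-4,4-dimethyl-6-{[2,4,6-tris(benzyloxy)phenyl]methyl}cyclohexa-2,5-dien-1-one | CCCC(=O)C1=C(O)C(C)(C)C(O)=C(Cc2c(OCc3ccccc3)cc(OCc3ccccc3)cc2OCc2ccccc2)C1=O
A4 | alternative 2 | methyl 2,2-dimethyl-3,5,7-trioxo-4-{[2,4,6-tris(benzyloxy)phenyl]methyl}decanoate | COC(=O)C(C)(C)C(=O)C(Cc1c(OCc2ccccc2)cc(OCc2ccccc2)cc1OCc1ccccc1)C(=O)CC(=O)CCC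
A5 | alternative 3 | 1-{2-ethoxy-4,6-dihydroxy-5-{[2,4,6-tris(benzyloxy)-3-methylphenyl]methyl}-3-{[2,4,6-tris(benzyloxy)phenyl]methyl}phenyl}butan-1-one | CCCC(=O)c1c(O)c(Cc2c(OCc3ccccc3)c(C)c(OCc3ccccc3)cc2OCc2ccccc2)c(O)c(Cc2c(OCc3ccccc3)cc(OCc3ccccc3)cc2OCc2ccccc2)c1OCC
A6 | alternative 3 | 1-ethoxyhex-1-yn-3-one | CCCC(=O)C#COCC
A7 | alternative 3 | 1-methoxy-1,3-bis(trimethylsilyloxy)buta-1,3-diene bearing the [2,4,6-tris(benzyloxy)-3-methylphenyl]methyl group at C2 and the [2,4,6-tris(benzyloxy)phenyl]methyl group at C4 (silyl groups taken as trimethylsilyl; alkene geometry not defined) | COC(O[Si](C)(C)C)=C(Cc1c(OCc2ccccc2)c(C)c(OCc2ccccc2)cc1OCc1ccccc1)C(O[Si](C)(C)C)=CCc1c(OCc2ccccc2)cc(OCc2ccccc2)cc1OCc1ccccc1
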